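**Plan**

- Retrosynthesis: the target is symmetrical about its central CH2, so the two aryl–CH2 bonds there are cut first (formaldehyde). This leaves two identical ring A–CH2–ring B halves.
- In each half the propanoyl–ring A bond is cut. Ring A is then opened between its bridge-bearing carbon and the neighbouring carbonyl carbon that lies next to the CMe2 carbon. The resulting 3,5-dioxoheptanoate chain is cut between C4 and C5 into a 3-arylpropanoic acid and methyl 2,2-dimethyl-3-oxobutanoate.
- Enabling feature: ring A is a 2,2-dimethylcyclohexane-1,3,5-trione. That carbonyl carbon can therefore be an ester on the quaternary carbon (not enolisable), and the bridge-bearing carbon can be the terminal carbanion of a 1,3-diketone. The bridge CH2 and ring B ride in on the chain.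
- Forward: ring B is taken from flopropione with its propanoyl group already in place, so no Friedel–Crafts acylation is needed once the labile methylene bridge exists. It is formylated and benzylated, the aldehyde carbon becomes the bridge CH2 as the chain is grown and joined to the keto ester, ring A is closed and C-propanoylated, the benzyl ethers are removed, and two halves are joined by formaldehyde.
- Stereochemistry: the target has no stereocentre and no stereogenic double bond, so nothing has to be set.

Key step: step 5

Remark: enolates and phenolates are treated as ionised forms of the numbered compounds, and each enolised polyketone is drawn as a single tautomer.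

**Route**

Step 1
Reactants: 1 1-(2,4,6-trihydroxyphenyl)propan-1-one (flopropione)
Product: 3 2,4,6-trihydroxy-3-propanoylbenzaldehyde, via aryl iminium chloride 2 (not isolated)
Conditions: POCl3 (1.1 equiv), DMF, EtOAc, 0 °C to rt; then H2O, 60 °C
Reagents that add atoms: N,N-dimethylformamide, CN(C)C=O (formyl carbon); water, O (aldehyde oxygen)
Why: Vilsmeier–Haack formylation; the two free ring positions of 1 are equivalent, and the iminium group of 2 deactivates the ring against a second attack before hydrolysis releases the aldehyde.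

Step 2
Reactants: 3 2,4,6-trihydroxy-3-propanoylbenzaldehyde
Product: 4 2,4,6-tris(benzyloxy)-3-propanoylbenzaldehyde
Conditions: BnBr (4 equiv), K2CO3, DMF, 60 °C
Reagents that add atoms: benzyl bromide, BrCc1ccccc1
Why: Williamson etherification; a dipolar aprotic solvent favours O- over C-benzylation of the carbonyl-stabilised phenoxides, and excess bromide with warming should also capture the hydroxyl chelated between the two carbonyl groups.

Step 3
Reactants: 4 2,4,6-tris(benzyloxy)-3-propanoylbenzaldehyde; 5 Meldrum's acid (2,2-dimethyl-1,3-dioxane-4,6-dione)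
Product: 8 3-[2,4,6-tris(benzyloxy)-3-propanoylphenyl]propanoic acid, via arylidene Meldrum's acid 6 (not isolated), via benzyl Meldrum's acid 7 (not isolated)
Conditions: HCO2H–Et3N (5:2), 95–100 °C
Reagents that add atoms: none
Why: Reductive Knoevenagel sequence, in which condensation gives 6, formate transfers hydride to its electron-poor double bond to give 7, and 7 is cleaved with loss of acetone and CO2; formate without a transition metal should touch neither the benzyl ethers nor the hindered aryl ketone.

Step 4
Reactants: 8 3-[2,4,6-tris(benzyloxy)-3-propanoylphenyl]propanoic acid; 9 methyl 2,2-dimethyl-3-oxobutanoate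
Product: 11 methyl 2,2-dimethyl-3,5-dioxo-7-[2,4,6-tris(benzyloxy)-3-propanoylphenyl]heptanoate, via acyl imidazolide 10 (not isolated)
Conditions: 8, 1,1'-carbonyldiimidazole, THF, rt; then added to 9 + LiN(iPr)2 (3.2 equiv each), THF, −78 to −40 °C; 1 M HCl
Reagents that add atoms: none
Why: Crossed Claisen-type C-acylation of the kinetic methyl ketone enolate of 9 by an N-acylimidazole; the surplus enolate takes up the protons of the new diketone and of imidazole, the ester of 9 on its quaternary carbon is too hindered to self-condense at −78 °C, and acylation should outrun proton transfer from the doubly ortho-substituted aryl ketone.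

Step 5
Reactants: 11 methyl 2,2-dimethyl-3,5-dioxo-7-[2,4,6-tris(benzyloxy)-3-propanoylphenyl]heptanoate
Product: 12 3,5-dihydroxy-6,6-dimethyl-4-{[2,4,6-tris(benzyloxy)-3-propanoylphenyl]methyl}cyclohexa-2,4-dien-1-one (enol form of the 6,6-dimethyl-4-arylmethylcyclohexane-1,3,5-trione)
Conditions: LiN(iPr)2 (3.5 equiv), THF, −78 to 0 °C; then 1 M HCl
Reagents that add atoms: none
Why: In heptanoate numbering, LiN(iPr)2 removes in turn the central diketone proton at C4, an α-proton of the aryl ethyl ketone and a proton at C6; the C6 carbanion, the most nucleophilic site, adds to the ester carbonyl C1 and expels methoxide, and the new trione is held as its enolate so the closure does not reverse. This is a Dieckmann-type intramolecular Claisen acylation of a 1,3-diketone dianion, the known way from 2,2-dimethyl-3,5-dioxoalkanoates to filicinic acid-type triones. Ring A closes in the 6-(enolendo)-exo-trig mode, and the gem-dimethyl group at C2 favours the folded chain. No stereocentre is formed, because the bridge-bearing carbon ends as an enol carbon. The step needs C- over O-acylation and ring closure over intermolecular condensation: the ester on quaternary C2 cannot enolise and is shielded from outside attack, any enol lactone from O-attack should be reopened by the lithium methoxide set free and return to the carbanion while excess base remains, and the stabilised trione enolate is the sink. The ketone enolate on ring B should stay a spectator, since its carbon could reach the ester only through a twelve-membered ring.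

Step 6
Reactants: 12 3,5-dihydroxy-6,6-dimethyl-4-{[2,4,6-tris(benzyloxy)-3-propanoylphenyl]methyl}cyclohexa-2,4-dien-1-one; 13 propanoyl chloride
Product: 15 3,5-dihydroxy-6,6-dimethyl-2-propanoyl-4-{[2,4,6-tris(benzyloxy)-3-propanoylphenyl]methyl}cyclohexa-2,4-dien-1-one, via enol propanoate 14 (not isolated)
Conditions: EtCOCl (1.05 equiv), Et3N, CH2Cl2, 0 °C; then DMAP (0.2 equiv), rt
Reagents that add atoms: none
Why: O-acylation of the vinylogous acid followed by DMAP-catalysed O-to-C acyl transfer (Fries-type rearrangement of a 1,3-dione enol ester); whichever enol oxygen is acylated first, only the unsubstituted ring carbon between two carbonyl groups can give the fully enolised, hydrogen-bonded 2-acyl-1,3-dione, which is the thermodynamic sink.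

Step 7
Reactants: 15 3,5-dihydroxy-6,6-dimethyl-2-propanoyl-4-{[2,4,6-tris(benzyloxy)-3-propanoylphenyl]methyl}cyclohexa-2,4-dien-1-one
Product: 16 3,5-dihydroxy-6,6-dimethyl-2-propanoyl-4-[(2,4,6-trihydroxy-3-propanoylphenyl)methyl]cyclohexa-2,4-dien-1-one
Conditions: H2 (1 atm), 10% Pd/C, EtOAc–MeOH, rt
Reagents that add atoms: none
Why: Hydrogenolysis of aryl benzyl ethers; the C–C bridge, the enolised acyl-trione of ring A and the aryl ketone, which becomes chelated as the phenols appear, should not be reduced at one atmosphere in a neutral solvent.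

Step 8
Reactants: 16 3,5-dihydroxy-6,6-dimethyl-2-propanoyl-4-[(2,4,6-trihydroxy-3-propanoylphenyl)methyl]cyclohexa-2,4-dien-1-one (two equivalents); 17 formaldehyde
Product: 19 bis{2,4,6-trihydroxy-3-[(2,6-dihydroxy-3,3-dimethyl-4-oxo-5-propanoylcyclohexa-1,5-dien-1-yl)methyl]-5-propanoylphenyl}methane (CNP0541376.0), via hydroxymethyl phenol 18 (not isolated)
Conditions: 37% aq. CH2O (0.5 equiv), 1% aq. NaOH, 0 °C, short contact; then 1 M HCl
Reagents that add atoms: none
Why: Formaldehyde condensation of acylphloroglucinols to methylene-bis compounds, in which the phenolate is hydroxymethylated at the only free ring B carbon to give 18 and 18 then alkylates a second phenolate at the same position with loss of water; ring A has no free nucleophilic carbon, so only the ring B to ring B bridge can form, and the cold, brief alkaline contact is meant to limit bridge exchange.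

**Compound list**

1 | 1-(2,4,6-trihydroxyphenyl)propan-1-one (flopropione) | CCC(=O)c1c(O)cc(O)cc1O | starting material
2 | [(2,4,6-trihydroxy-3-propanoylphenyl)methylidene]dimethylammonium chloride | CCC(=O)c1c(O)cc(O)c(C=[N+](C)C)c1O.[Cl-] | intermediate
3 | 2,4,6-trihydroxy-3-propanoylbenzaldehyde | CCC(=O)c1c(O)cc(O)c(C=O)c1O | intermediate
4 | 2,4,6-tris(benzyloxy)-3-propanoylbenzaldehyde | CCC(=O)c1c(OCc2ccccc2)cc(OCc2ccccc2)c(C=O)c1OCc1ccccc1 | intermediate
5 | Meldrum's acid (2,2-dimethyl-1,3-dioxane-4,6-dione) | CC1(C)OC(=O)CC(=O)O1 | starting material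
6 | 5-{[2,4,6-tris(benzyloxy)-3-propanoylphenyl]methylidene}-2,2-dimethyl-1,3-dioxane-4,6-dione | CCC(=O)c1c(OCc2ccccc2)cc(OCc2ccccc2)c(C=C2C(=O)OC(C)(C)OC2=O)c1OCc1ccccc1 | intermediate
7 | 5-{[2,4,6-tris(benzyloxy)-3-propanoylphenyl]methyl}-2,2-dimethyl-1,3-dioxane-4,6-dione | CCC(=O)c1c(OCc2ccccc2)cc(OCc2ccccc2)c(CC2C(=O)OC(C)(C)OC2=O)c1OCc1ccccc1 | intermediate
8 | 3-[2,4,6-tris(benzyloxy)-3-propanoylphenyl]propanoic acid | CCC(=O)c1c(OCc2ccccc2)cc(OCc2ccccc2)c(CCC(=O)O)c1OCc1ccccc1 | intermediate
9 | methyl 2,2-dimethyl-3-oxobutanoate | COC(=O)C(C)(C)C(C)=O | starting material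
10 | 1-{3-[2,4,6-tris(benzyloxy)-3-propanoylphenyl]propanoyl}-1H-imidazole | CCC(=O)c1c(OCc2ccccc2)cc(OCc2ccccc2)c(CCC(=O)n2ccnc2)c1OCc1ccccc1 | intermediate
11 | methyl 2,2-dimethyl-3,5-dioxo-7-[2,4,6-tris(benzyloxy)-3-propanoylphenyl]heptanoate | COC(=O)C(C)(C)C(=O)CC(=O)CCc1c(OCc2ccccc2)cc(OCc2ccccc2)c(C(=O)CC)c1OCc1ccccc1 | intermediate
12 | 3,5-dihydroxy-6,6-dimethyl-4-{[2,4,6-tris(benzyloxy)-3-propanoylphenyl]methyl}cyclohexa-2,4-dien-1-one | CCC(=O)c1c(OCc2ccccc2)cc(OCc2ccccc2)c(CC2=C(O)C(C)(C)C(=O)C=C2O)c1OCc1ccccc1 | intermediate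
13 | propanoyl chloride | CCC(=O)Cl | starting material
14 | 5-hydroxy-4,4-dimethyl-3-oxo-6-{[2,4,6-tris(benzyloxy)-3-propanoylphenyl]methyl}cyclohexa-1,5-dien-1-yl propanoate (one of the possible enol ester regioisomers) | CCC(=O)OC1=CC(=O)C(C)(C)C(O)=C1Cc1c(OCc2ccccc2)cc(OCc2ccccc2)c(C(=O)CC)c1OCc1ccccc1 | intermediate
15 | 3,5-dihydroxy-6,6-dimethyl-2-propanoyl-4-{[2,4,6-tris(benzyloxy)-3-propanoylphenyl]methyl}cyclohexa-2,4-dien-1-one | CCC(=O)C1=C(O)C(Cc2c(OCc3ccccc3)cc(OCc3ccccc3)c(C(=O)CC)c2OCc2ccccc2)=C(O)C(C)(C)C1=O | intermediate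
16 | 3,5-dihydroxy-6,6-dimethyl-2-propanoyl-4-[(2,4,6-trihydroxy-3-propanoylphenyl)methyl]cyclohexa-2,4-dien-1-one | CCC(=O)C1=C(O)C(Cc2c(O)cc(O)c(C(=O)CC)c2O)=C(O)C(C)(C)C1=O | intermediate
17 | formaldehyde | C=O | starting material
18 | 3,5-dihydroxy-4-{[2,4,6-trihydroxy-3-(hydroxymethyl)-5-propanoylphenyl]methyl}-6,6-dimethyl-2-propanoylcyclohexa-2,4-dien-1-one | CCC(=O)C1=C(O)C(Cc2c(O)c(CO)c(O)c(C(=O)CC)c2O)=C(O)C(C)(C)C1=O | intermediate
19 | bis{2,4,6-trihydroxy-3-[(2,6-dihydroxy-3,3-dimethyl-4-oxo-5-propanoylcyclohexa-1,5-dien-1-yl)methyl]-5-propanoylphenyl}methane (CNP0541376.0) | CCC(=O)C1=C(O)C(Cc2c(O)c(Cc3c(O)c(CC4=C(O)C(C)(C)C(=O)C(C(=O)CC)=C4O)c(O)c(C(=O)CC)c3O)c(O)c(C(=O)CC)c2O)=C(O)C(C)(C)C1=O | target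

**Count and risks**

Total step count: 8. Longest linear sequence: 8 steps (1 to 19); compounds 5, 9, 13 and 17 are used as purchased.

Steps most likely to fail:

1. Step 5 (ring closure). The third deprotonation may stay incomplete because the aryl ketone holds base, and intermolecular Claisen condensation or O-acylation may then outrun the closure of ring A. The fallback sets out from 1 and 4 and comes back at 15. Flopropione 1 would be methylated twice at one free ring carbon (MeI, NaOMe, MeOH) to 3,5-dihydroxy-6,6-dimethyl-2-propanoylcyclohexa-2,4-dien-1-one (propionylfilicinic acid) F1. F1 would then be joined to aldehyde 4 by reductive alkylation, that is Knoevenagel condensation under L-proline catalysis with hydride transfer from Hantzsch ester (diethyl 2,6-dimethyl-1,4-dihydropyridine-3,5-dicarboxylate). Ring A then arrives ready-made, the bridge bond is formed on the finished ring, and steps 3 to 6 are bypassed.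

2. Step 8 (joining the halves). In alkali the existing ring A–CH2–ring B bridges may be cleaved and recombined, scrambling the units, or the coupling may stall at the hydroxymethyl stage. The fallback sets out from 16 and comes back at 19. One half of 16 would be treated with N,N-dimethylmethyleneiminium iodide in MeCN to give the Mannich base 4-({3-[(dimethylamino)methyl]-2,4,6-trihydroxy-5-propanoylphenyl}methyl)-3,5-dihydroxy-6,6-dimethyl-2-propanoylcyclohexa-2,4-dien-1-one F2. Heating F2 with the second half of 16 in dioxane, without added base, should expel dimethylamine and alkylate the free ring B carbon of 16 to give 19.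

3. Step 4 (joining the chain). Proton transfer from the aryl ethyl ketone or from the acyl imidazolide to the enolate, or O-acylation and double acylation, may replace clean C-acylation. The fallback sets out from 8 and comes back at 11, and it replaces the acylation by an aldol addition, which consumes no second equivalent of enolate. Acid 8 would be reduced with BH3·SMe2 to 1-[2,4,6-tris(benzyloxy)-3-(3-hydroxypropyl)phenyl]propan-1-one F3 and oxidised with Dess–Martin periodinane to 3-[2,4,6-tris(benzyloxy)-3-propanoylphenyl]propanal F4. The lithium enolate of 9 would be added to F4 at −78 °C to give racemic methyl 5-hydroxy-2,2-dimethyl-3-oxo-7-[2,4,6-tris(benzyloxy)-3-propanoylphenyl]heptanoate F5. A second Dess–Martin oxidation would turn F5 into the diketone 11.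

**Further compounds**

F1 | step 5 | 3,5-dihydroxy-6,6-dimethyl-2-propanoylcyclohexa-2,4-dien-1-one (propionylfilicinic acid) | CCC(=O)C1=C(O)C=C(O)C(C)(C)C1=O
F2 | step 8 | 4-({3-[(dimethylamino)methyl]-2,4,6-trihydroxy-5-propanoylphenyl}methyl)-3,5-dihydroxy-6,6-dimethyl-2-propanoylcyclohexa-2,4-dien-1-one | CCC(=O)C1=C(O)C(Cc2c(O)c(CN(C)C)c(O)c(C(=O)CC)c2O)=C(O)C(C)(C)C1=O
F3 | step 4 | 1-[2,4,6-tris(benzyloxy)-3-(3-hydroxypropyl)phenyl]propan-1-one | CCC(=O)c1c(OCc2ccccc2)cc(OCc2ccccc2)c(CCCO)c1OCc1ccccc1
F4 | step 4 | 3-[2,4,6-tris(benzyloxy)-3-propanoylphenyl]propanal | CCC(=O)c1c(OCc2ccccc2)cc(OCc2ccccc2)c(CCC=O)c1OCc1ccccc1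
F5 | step 4 | methyl 5-hydroxy-2,2-dimethyl-3-oxo-7-[2,4,6-tris(benzyloxy)-3-propanoylphenyl]heptanoate (racemic) | COC(=O)C(C)(C)C(=O)CC(O)CCc1c(OCc2ccccc2)cc(OCc2ccccc2)c(C(=O)CC)c1OCc1ccccc1
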